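Numbering (2-benzoxepine, used for every intermediate): C1 lactone C=O, O2, C3, C4(CO2H)=C5, C5a, C6 (isopropyl), C7, C8, C9 (carbinol), C9a; half A is the free-diol half, half B the free-acid half. Retrosynthetic cuts, in order: the ester O–C bond between the C4 carboxyl of A and the C9-CH2O of B; then in each half the two C9–O bonds, C4=C5, O2–C3, the exocyclic C9=C bond, and last C5a–C6 together with C9–C9a.
Enabling feature: each half holds the cyclohexane C5a–C6–C7–C8–C9–C9a with vicinal trans carbon arms (C1 on C9a, C5 on C5a) flanked by isopropyl on C6 and oxygen on C9. This is the pattern of a fumarate/1-oxy-4-alkyl-diene [4+2] adduct, and half B is the mirror image of half A, so the two hands of one ligand supply both halves.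
Forward order of rings: cyclohexene by catalytic Diels–Alder reaction (step 4; mirror twin step 16); C1 is then parked at the alcohol level in a temporary trans γ-lactone with C5, so that the C9 ketone is methylenated without ever being β to a carboxyl group; lactol/Wittig gives the C5a-vinyl group, C1 returns to the acid, and the seven-membered lactone closes by ring-closing metathesis.
Union: the primary C9-CH2OH of B is acylated by the C4 acid of A; the diol of A is then unveiled from its exocyclic methylene and the tert-butyl ester is cleaved.
Stereochemistry: C6, C5a and C9a (plus a sacrificial C9 centre) come from the Diels–Alder step (E,E-diene, E-dienophile, endo imide, ligand-controlled face); the C9 carbinol of each half comes from equatorial osmylation of the exocyclic alkene (substrate control).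

Key step: step 4

Assumption: by the square-planar chelate model the (S,S) ligand is assigned to the half-A hand (diene on the Re face of the imide α-carbon); if the adduct proves to be of the other hand, the two ligand enantiomers change places between steps 4 and 16 and nothing else changes.

Step 1
Reactants: 1 3-methylbutanal; 2 (triphenylphosphoranylidene)acetaldehyde
Product: 3 (E)-5-methylhex-2-enal
Conditions: 1 in excess, toluene, 80 °C
Reagents that add atoms: none
Why: Wittig olefination with a formyl-stabilised ylide should give the (E)-enal selectively and stop after one homologation when the aldehyde is in excess.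

Step 2
Reactants: 3 (E)-5-methylhex-2-enal
Product: 4 (1E,3E)-5-methylhexa-1,3-dien-1-yl acetate
Conditions: isopropenyl acetate (excess), TsOH·H2O (cat.), 95 °C, acetone distilled off
Reagents that add atoms: isopropenyl acetate, CC(=C)OC(C)=O
Why: Acid-catalysed enol acetylation (transesterification, acetone removed) converts the enal through its γ-position into the conjugated dienyl acetate, the (1E,3E) isomer being the expected main form and the only one able to reach the s-cis geometry needed in step 4, so minor 1Z material is a spectator.

Step 3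
Reactants: 5 ethyl (E)-4-chloro-4-oxobut-2-enoate (ethyl fumaroyl chloride); 6 oxazolidin-2-one
Product: 7 ethyl (E)-4-oxo-4-(2-oxooxazolidin-3-yl)but-2-enoate
Conditions: 6, n-BuLi, THF, −78 °C; then 5, −78 → 0 °C
Reagents that add atoms: none
Why: N-Acylation of the lithiated oxazolidinone with the acid chloride at low temperature gives the imide without touching the fumarate double bond or the ethyl ester.

Step 4
Reactants: 4 (1E,3E)-5-methylhexa-1,3-dien-1-yl acetate; 7 ethyl (E)-4-oxo-4-(2-oxooxazolidin-3-yl)but-2-enoate
Product: 8 A-hand cycloadduct, ethyl (1R,2S,5R,6S)-5-acetoxy-2-isopropyl-6-(2-oxooxazolidine-3-carbonyl)cyclohex-3-ene-1-carboxylate (C9 acetoxy, C1 imide carbonyl on C9a and C6 isopropyl mutually cis; C5 ester on C5a trans to them)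
Conditions: [Cu((S,S)-t-Bu-box)](SbF6)2 (10 mol%; from CuCl2, AgSbF6 and (S,S)-2,2'-isopropylidenebis(4-tert-butyl-2-oxazoline)), CH2Cl2, −20 °C → rt
Reagents that add atoms: none
Why: The imide binds the divalent copper centre of the bis(oxazoline) complex through both carbonyl oxygens, which fixes the enoyl unit s-cis, lowers its LUMO and lets the E,E-diene add in a concerted, asynchronous, suprafacial [4+2] cycloaddition; the closest known reaction type is the copper bis(oxazoline)-catalysed Diels–Alder reaction of N-enoyl oxazolidinones with 1-acyloxy dienes. The cyclohexene ring C5a–C6–C7–C8–C9–C9a closes by this intermolecular cycloaddition, C5a–C6 and C9–C9a being formed in the same step. The cis relation of C6 and C9 follows from the E,E geometry of the diene, the trans relation of C5a and C9a from the E geometry of the fumarate, and the cis placement of C1 relative to acetoxy and isopropyl from the endo position of the chelated imide. The absolute configuration comes from the ligand, one tert-butyl group of which shields one face of the bound dienophile so that the diene should add to the Re face of the imide α-carbon. The step needs regioselectivity (imide α-carbon bonded to the acetoxy-bearing terminus), which the acetoxy donor secures by making the remote diene terminus the nucleophilic partner of the imide β-carbon, and endo and facial selectivity, which rest on the two-point chelation and the ligand hand.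

Step 5
Reactants: 8 A-hand cycloadduct
Product: 9 A-hand saturated adduct, ethyl 3-acetoxy-6-isopropyl-2-(2-oxooxazolidine-3-carbonyl)cyclohexane-1-carboxylate (configuration unchanged)
Conditions: H2 (1 atm), PtO2 (cat.), EtOAc, rt
Reagents that add atoms: none
Why: Heterogeneous hydrogenation saturates the only C=C bond (C7=C8), platinum being chosen over palladium to avoid hydrogenolysis of the allylic C9 acetate, and no stereocentre is made or touched.

Step 6
Reactants: 9 A-hand saturated adduct
Product: 10 A-hand hydroxymethyl ester, ethyl 3-acetoxy-2-(hydroxymethyl)-6-isopropylcyclohexane-1-carboxylate (C1 now CH2OH)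
Conditions: NaBH4, THF/H2O (4:1), 0 °C → rt
Reagents that add atoms: none
Why: Borohydride reduction of an N-acyl oxazolidinone in wet THF cleaves the activated exocyclic imide carbonyl to the primary alcohol while the far less electrophilic ethyl ester and acetate are left, so C1 reaches the alcohol level with C9a untouched.

Step 7
Reactants: 10 A-hand hydroxymethyl ester
Product: 12 A-hand hydroxy lactone, trans-fused 4-hydroxy-7-isopropylhexahydroisobenzofuran-1(3H)-one (C5 is the lactone carbonyl, C1 the OCH2; C9–OH cis to C1 and to isopropyl), via diol ester 11 (not isolated)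
Conditions: K2CO3 (cat.), MeOH, 0 °C → rt; then AcOH, evaporation; CSA (cat.), toluene, 50 °C
Reagents that add atoms: none
Why: Base-catalysed methanolysis removes the acetate and acid catalysis then closes the C1 alcohol onto the C5 ester (trans-fused γ-lactonisation), which ties up the C1 oxygen without a protecting group, and any material that has already lactonised or suffered acetyl migration converges on the same product.

Step 8
Reactants: 12 A-hand hydroxy lactone
Product: 13 A-hand keto lactone, trans-fused 7-isopropylhexahydroisobenzofuran-1,4-dione (C9 ketone)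
Conditions: Dess–Martin periodinane, CH2Cl2, rt
Reagents that add atoms: none
Why: Dess–Martin oxidation of the lone secondary alcohol gives the C9 ketone under neutral conditions that should neither eliminate the β-acyloxymethyl group nor epimerise C9a, and with C1 at the alcohol level the ketone is not part of a β-keto acid system.

Step 9
Reactants: 13 A-hand keto lactone
Product: 14 A-hand methylene lactone, trans-fused 7-isopropyl-4-methylidenehexahydroisobenzofuran-1(3H)-one
Conditions: Zn, CH2Br2, TiCl4 (preformed reagent), THF/CH2Cl2, 0 °C → rt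
Reagents that add atoms: dibromomethane, BrCBr
Why: Lombardo methylenation with the non-basic zinc/titanium methylene reagent converts the ketone into the exocyclic alkene chemoselectively beside the lactone and avoids the E1cB loss of the β-acyloxy group that a basic phosphorus ylide would risk.

Step 10
Reactants: 14 A-hand methylene lactone
Product: 15 A-hand lactol, 7-isopropyl-4-methylideneoctahydroisobenzofuran-1-ol (mixture of anomers)
Conditions: i-Bu2AlH (1.1 equiv), CH2Cl2, −78 °C
Reagents that add atoms: none
Why: Partial reduction of a γ-lactone with one equivalent of i-Bu2AlH at −78 °C stops at the lactol, which brings C5 to the aldehyde level, and the new hemiacetal centre is of no consequence.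

Step 11
Reactants: 15 A-hand lactol
Product: 16 A-hand diene alcohol, (2-ethenyl-3-isopropyl-6-methylidenecyclohexyl)methanol (C1H2OH cis to isopropyl, vinyl trans to both)
Conditions: Ph3PCH3Br, KOt-Bu (3 equiv each), THF, 0 °C → rt
Reagents that add atoms: methyltriphenylphosphonium bromide (as its ylide), C[P+](c1ccccc1)(c1ccccc1)c1ccccc1.[Br-]
Why: Wittig methylenation of a lactol with excess ylide (opening of the lactolate and olefination at C5) installs the C5a-vinyl group and frees the C1 primary alcohol, C5a remaining in its all-equatorial and thermodynamically preferred configuration.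

Step 12
Reactants: 16 A-hand diene alcohol
Product: 17 A-hand diene acid, 2-ethenyl-3-isopropyl-6-methylidenecyclohexane-1-carboxylic acid
Conditions: TEMPO (cat.), PhI(OAc)2 (2.2 equiv), MeCN/H2O (1:1), rt
Reagents that add atoms: water, O
Why: Oxoammonium (TEMPO/PhI(OAc)2) oxidation in aqueous acetonitrile takes the primary alcohol through to the carboxylic acid without touching either alkene, returning C1 to the acid level now that the C9 carbonyl is gone.

Step 13
Reactants: 17 A-hand diene acid; 18 tert-butyl 2-(bromomethyl)acrylate
Product: 19 A-hand triene diester, 2-(tert-butoxycarbonyl)prop-2-en-1-yl 2-ethenyl-3-isopropyl-6-methylidenecyclohexane-1-carboxylate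
Conditions: Cs2CO3, DMF, 0 °C → rt
Reagents that add atoms: none
Why: O-Alkylation of the caesium carboxylate with the allylic bromide (SN2, or SN2' to the same product) forms the O2–C3 bond and brings in C3, C4 and the protected C4 carboxyl.

Step 14
Reactants: 19 A-hand triene diester
Product: 20 A-hand oxepinone ester, tert-butyl (5aS,6R,9aS)-6-isopropyl-9-methylidene-1-oxo-1,3,5a,6,7,8,9,9a-octahydro-2-benzoxepine-4-carboxylate
Conditions: second-generation Hoveyda–Grubbs catalyst, RuCl2(H2IMes)(=CH-C6H4-2-O-i-Pr) (10 mol%), toluene (2 mM), 80 °C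
Reagents that add atoms: none
Why: Ring-closing metathesis between the C5a-vinyl group and the 1,1-disubstituted acrylate alkene forms C4=C5 and the seven-membered lactone on the rigid trans-1,2-disubstituted cyclohexane with loss of ethene, the ring enforcing the alkene geometry and the hindered C9 methylene expected to stay out of the reaction.

Step 15
Reactants: 20 A-hand oxepinone ester
Product: 22 A-hand acid, (5aS,6R,9aS)-6-isopropyl-9-methylidene-1-oxo-1,3,5a,6,7,8,9,9a-octahydro-2-benzoxepine-4-carboxylic acid, via silyl ester 21 (not isolated)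
Conditions: TMSOTf, 2,6-lutidine, CH2Cl2, 0 °C; then aqueous citric acid work-up
Reagents that add atoms: trimethylsilyl triflate, C[Si](C)(C)OS(=O)(=O)C(F)(F)F (its silyl group is carried only by intermediate 21; none of its atoms remain in 22)
Why: Silyl triflate-mediated cleavage of the tert-butyl ester (O-silylation, loss of 2-methylpropene, hydrolysis of the silyl ester on work-up) frees the C4 acid without a protic acid that could add to or isomerise the exocyclic alkene.

Step 16
Reactants: 4 (1E,3E)-5-methylhexa-1,3-dien-1-yl acetate; 7 ethyl (E)-4-oxo-4-(2-oxooxazolidin-3-yl)but-2-enoate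
Product: 23 B-hand cycloadduct, ethyl (1S,2R,5S,6R)-5-acetoxy-2-isopropyl-6-(2-oxooxazolidine-3-carbonyl)cyclohex-3-ene-1-carboxylate (enantiomer of 8)
Conditions: [Cu((R,R)-t-Bu-box)](SbF6)2 (10 mol%; from CuCl2, AgSbF6 and (R,R)-2,2'-isopropylidenebis(4-tert-butyl-2-oxazoline)), CH2Cl2, −20 °C → rt
Reagents that add atoms: none
Why: The same copper bis(oxazoline)-catalysed Diels–Alder reaction as in step 4 run with the enantiomeric catalyst, which should open the opposite face of the chelated imide and so give the mirror-image adduct with the same regio- and endo selectivity.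

Step 17
Reactants: 23 B-hand cycloadduct
Product: 24 B-hand saturated adduct (enantiomer of 9)
Conditions: H2 (1 atm), PtO2 (cat.), EtOAc, rt
Reagents that add atoms: none
Why: Platinum-catalysed hydrogenation of the C7=C8 bond as in step 5, applied to the enantiomer.

Step 18
Reactants: 24 B-hand saturated adduct
Product: 25 B-hand hydroxymethyl ester (enantiomer of 10)
Conditions: NaBH4, THF/H2O (4:1), 0 °C → rt
Reagents that add atoms: none
Why: Chemoselective borohydride reduction of the imide carbonyl to the C1 primary alcohol as in step 6, applied to the enantiomer.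

Step 19
Reactants: 25 B-hand hydroxymethyl ester
Product: 27 B-hand hydroxy lactone (enantiomer of 12), via diol ester 26 (not isolated)
Conditions: K2CO3 (cat.), MeOH, 0 °C → rt; then AcOH, evaporation; CSA (cat.), toluene, 50 °C
Reagents that add atoms: none
Why: Acetate methanolysis followed by acid-catalysed trans-fused γ-lactonisation as in step 7, applied to the enantiomer.

Step 20
Reactants: 27 B-hand hydroxy lactone
Product: 28 B-hand keto lactone (enantiomer of 13)
Conditions: Dess–Martin periodinane, CH2Cl2, rt
Reagents that add atoms: none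
Why: Dess–Martin oxidation of the C9 alcohol to the ketone as in step 8, applied to the enantiomer.

Step 21
Reactants: 28 B-hand keto lactone
Product: 29 B-hand methylene lactone (enantiomer of 14)
Conditions: Zn, CH2Br2, TiCl4 (preformed reagent), THF/CH2Cl2, 0 °C → rt
Reagents that add atoms: dibromomethane, BrCBr
Why: Non-basic Lombardo methylenation of the C9 ketone as in step 9, applied to the enantiomer.

Step 22
Reactants: 29 B-hand methylene lactone
Product: 30 B-hand lactol (enantiomer of 15, mixture of anomers)
Conditions: i-Bu2AlH (1.1 equiv), CH2Cl2, −78 °C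
Reagents that add atoms: none
Why: Partial i-Bu2AlH reduction of the γ-lactone to the lactol as in step 10, applied to the enantiomer.

Step 23
Reactants: 30 B-hand lactol
Product: 31 B-hand diene alcohol (enantiomer of 16)
Conditions: Ph3PCH3Br, KOt-Bu (3 equiv each), THF, 0 °C → rt
Reagents that add atoms: methyltriphenylphosphonium bromide (as its ylide), C[P+](c1ccccc1)(c1ccccc1)c1ccccc1.[Br-]
Why: Wittig methylenation of the lactol as in step 11, applied to the enantiomer.

Step 24
Reactants: 31 B-hand diene alcohol
Product: 32 B-hand diene acid (enantiomer of 17)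
Conditions: TEMPO (cat.), PhI(OAc)2 (2.2 equiv), MeCN/H2O (1:1), rt
Reagents that add atoms: water, O
Why: Oxoammonium oxidation of the C1 primary alcohol to the acid as in step 12, applied to the enantiomer.

Step 25
Reactants: 32 B-hand diene acid; 18 tert-butyl 2-(bromomethyl)acrylate
Product: 33 B-hand triene diester (enantiomer of 19)
Conditions: Cs2CO3, DMF, 0 °C → rt
Reagents that add atoms: none
Why: Carboxylate O-alkylation with the allylic bromide as in step 13, applied to the enantiomer.

Step 26
Reactants: 33 B-hand triene diester
Product: 34 B-hand oxepinone ester, tert-butyl (5aR,6S,9aR)-6-isopropyl-9-methylidene-1-oxo-1,3,5a,6,7,8,9,9a-octahydro-2-benzoxepine-4-carboxylate (enantiomer of 20)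
Conditions: second-generation Hoveyda–Grubbs catalyst, RuCl2(H2IMes)(=CH-C6H4-2-O-i-Pr) (10 mol%), toluene (2 mM), 80 °C
Reagents that add atoms: none
Why: Ring-closing metathesis to the seven-membered lactone as in step 14, applied to the enantiomer.

Step 27
Reactants: 34 B-hand oxepinone ester
Product: 35 B-hand diol ester, tert-butyl (5aR,6S,9R,9aR)-9-hydroxy-9-(hydroxymethyl)-6-isopropyl-1-oxo-1,3,5a,6,7,8,9,9a-octahydro-2-benzoxepine-4-carboxylate
Conditions: OsO4 (cat.), NMO, acetone/H2O (4:1), 0 °C → rt
Reagents that add atoms: N-methylmorpholine N-oxide, C[N+]1([O-])CCOCC1; water, O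
Why: Upjohn dihydroxylation in which OsO4 should add to the exocyclic alkene from the equatorial direction, away from the syn-axial hydrogens on C7 and C5a and from the C1 carbonyl on C9a, so that the tertiary OH becomes equatorial and trans to C1 (9R) and the CH2OH axial, while the electron-poor C4=C5 bond is left.

Step 28
Reactants: 22 A-hand acid; 35 B-hand diol ester
Product: 36 coupled ester, the C4 carboxyl of the half-A methylene lactone esterified with the C9-CH2OH of the half-B tert-butyl ester (tertiary C9–OH of B free)
Conditions: 2-methyl-6-nitrobenzoic anhydride, DMAP, Et3N, CH2Cl2, rt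
Reagents that add atoms: none
Why: Shiina mixed-anhydride esterification activates the C4 acid of 22 and should acylate the primary hydroxyl of 35 selectively, the tertiary C9–OH being too hindered to compete, and no stereocentre is involved.

Step 29
Reactants: 36 coupled ester
Product: 37 triol tert-butyl ester (half A now carries the C9 tertiary OH and CH2OH; half B unchanged)
Conditions: OsO4 (cat.), NMO, acetone/H2O (4:1), 0 °C → rt
Reagents that add atoms: N-methylmorpholine N-oxide, C[N+]1([O-])CCOCC1; water, O
Why: Upjohn dihydroxylation as in step 27 on the only electron-rich alkene, equatorial attack setting the half-A C9 carbinol (9S) trans to C1 while the two electron-poor ring enoates are left.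

Step 30
Reactants: 37 triol tert-butyl ester
Product: 38 CNP0340505.1 (target)
Conditions: TFA/CH2Cl2 (1:4), 0 °C
Reagents that add atoms: none
Why: Acidolysis of the tert-butyl ester with loss of 2-methylpropene frees the C4 acid of half B at a temperature at which the two lactones, the enoate ester link and the three hydroxyls should survive.

Compound list
1 | 3-methylbutanal | CC(C)CC=O | starting material
2 | (triphenylphosphoranylidene)acetaldehyde | O=CC=P(c1ccccc1)(c1ccccc1)c1ccccc1 | starting material
3 | (E)-5-methylhex-2-enal | CC(C)C/C=C/C=O | intermediate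
4 | (1E,3E)-5-methylhexa-1,3-dien-1-yl acetate | CC(C)/C=C/C=C/OC(C)=O | intermediate
5 | ethyl (E)-4-chloro-4-oxobut-2-enoate | CCOC(=O)/C=C/C(=O)Cl | starting material
6 | oxazolidin-2-one | O=C1NCCO1 | starting material
7 | ethyl (E)-4-oxo-4-(2-oxooxazolidin-3-yl)but-2-enoate | CCOC(=O)/C=C/C(=O)N1CCOC1=O | intermediate
8 | A-hand cycloadduct, ethyl (1R,2S,5R,6S)-5-acetoxy-2-isopropyl-6-(2-oxooxazolidine-3-carbonyl)cyclohex-3-ene-1-carboxylate | CC(C)[C@H]1C=C[C@@H](OC(C)=O)[C@@H](C(=O)N2CCOC2=O)[C@@H]1C(=O)OCC | intermediate
9 | A-hand saturated adduct (cyclohexane; acetoxy, imide and isopropyl cis, ester trans) | CC(C)[C@H]1CC[C@@H](OC(C)=O)[C@@H](C(=O)N2CCOC2=O)[C@@H]1C(=O)OCC | intermediate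
10 | A-hand hydroxymethyl ester (C1 as CH2OH, C9 acetate, C5 ethyl ester) | CC(C)[C@H]1CC[C@@H](OC(C)=O)[C@@H](CO)[C@@H]1C(=O)OCC | intermediate
11 | A-hand diol ester (C9–OH, C1H2OH, C5 ethyl ester) | CC(C)[C@H]1CC[C@@H](O)[C@@H](CO)[C@@H]1C(=O)OCC | intermediate (not isolated)
12 | A-hand hydroxy lactone, trans-fused 4-hydroxy-7-isopropylhexahydroisobenzofuran-1(3H)-one | CC(C)[C@H]1CC[C@@H](O)[C@H]2COC(=O)[C@H]12 | intermediate
13 | A-hand keto lactone, trans-fused 7-isopropylhexahydroisobenzofuran-1,4-dione | CC(C)[C@H]1CCC(=O)[C@H]2COC(=O)[C@H]12 | intermediate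
14 | A-hand methylene lactone, trans-fused 7-isopropyl-4-methylidenehexahydroisobenzofuran-1(3H)-one | CC(C)[C@H]1CCC(=C)[C@H]2COC(=O)[C@H]12 | intermediate
15 | A-hand lactol, 7-isopropyl-4-methylideneoctahydroisobenzofuran-1-ol (anomers) | CC(C)[C@H]1CCC(=C)[C@H]2COC(O)[C@H]12 | intermediate
16 | A-hand diene alcohol, (2-ethenyl-3-isopropyl-6-methylidenecyclohexyl)methanol | CC(C)[C@H]1CCC(=C)[C@@H](CO)[C@@H]1C=C | intermediate
17 | A-hand diene acid, 2-ethenyl-3-isopropyl-6-methylidenecyclohexane-1-carboxylic acid | CC(C)[C@H]1CCC(=C)[C@@H](C(=O)O)[C@@H]1C=C | intermediate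
18 | tert-butyl 2-(bromomethyl)acrylate | C=C(CBr)C(=O)OC(C)(C)C | starting material
19 | A-hand triene diester, 2-(tert-butoxycarbonyl)prop-2-en-1-yl ester of 17 | CC(C)[C@H]1CCC(=C)[C@@H](C(=O)OCC(=C)C(=O)OC(C)(C)C)[C@@H]1C=C | intermediate
20 | A-hand oxepinone ester, tert-butyl (5aS,6R,9aS)-6-isopropyl-9-methylidene-1-oxo-1,3,5a,6,7,8,9,9a-octahydro-2-benzoxepine-4-carboxylate | CC(C)[C@H]1CCC(=C)[C@H]2C(=O)OCC(C(=O)OC(C)(C)C)=C[C@H]12 | intermediate
21 | trimethylsilyl ester of 22 | CC(C)[C@H]1CCC(=C)[C@H]2C(=O)OCC(C(=O)O[Si](C)(C)C)=C[C@H]12 | intermediate (not isolated)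
22 | A-hand acid, (5aS,6R,9aS)-6-isopropyl-9-methylidene-1-oxo-1,3,5a,6,7,8,9,9a-octahydro-2-benzoxepine-4-carboxylic acid | CC(C)[C@H]1CCC(=C)[C@H]2C(=O)OCC(C(=O)O)=C[C@H]12 | intermediate
23 | B-hand cycloadduct, ethyl (1S,2R,5S,6R)-5-acetoxy-2-isopropyl-6-(2-oxooxazolidine-3-carbonyl)cyclohex-3-ene-1-carboxylate | CC(C)[C@@H]1C=C[C@H](OC(C)=O)[C@H](C(=O)N2CCOC2=O)[C@H]1C(=O)OCC | intermediate
24 | B-hand saturated adduct (enantiomer of 9) | CC(C)[C@@H]1CC[C@H](OC(C)=O)[C@H](C(=O)N2CCOC2=O)[C@H]1C(=O)OCC | intermediate
25 | B-hand hydroxymethyl ester (enantiomer of 10) | CC(C)[C@@H]1CC[C@H](OC(C)=O)[C@H](CO)[C@H]1C(=O)OCC | intermediate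
26 | B-hand diol ester (enantiomer of 11) | CC(C)[C@@H]1CC[C@H](O)[C@H](CO)[C@H]1C(=O)OCC | intermediate (not isolated)
27 | B-hand hydroxy lactone (enantiomer of 12) | CC(C)[C@@H]1CC[C@H](O)[C@@H]2COC(=O)[C@@H]12 | intermediate
28 | B-hand keto lactone (enantiomer of 13) | CC(C)[C@@H]1CCC(=O)[C@@H]2COC(=O)[C@@H]12 | intermediate
29 | B-hand methylene lactone (enantiomer of 14) | CC(C)[C@@H]1CCC(=C)[C@@H]2COC(=O)[C@@H]12 | intermediate
30 | B-hand lactol (enantiomer of 15, anomers) | CC(C)[C@@H]1CCC(=C)[C@@H]2COC(O)[C@@H]12 | intermediate
31 | B-hand diene alcohol (enantiomer of 16) | CC(C)[C@@H]1CCC(=C)[C@H](CO)[C@H]1C=C | intermediate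
32 | B-hand diene acid (enantiomer of 17) | CC(C)[C@@H]1CCC(=C)[C@H](C(=O)O)[C@H]1C=C | intermediate
33 | B-hand triene diester (enantiomer of 19) | CC(C)[C@@H]1CCC(=C)[C@H](C(=O)OCC(=C)C(=O)OC(C)(C)C)[C@H]1C=C | intermediate
34 | B-hand oxepinone ester, tert-butyl (5aR,6S,9aR)-6-isopropyl-9-methylidene-1-oxo-1,3,5a,6,7,8,9,9a-octahydro-2-benzoxepine-4-carboxylate | CC(C)[C@@H]1CCC(=C)[C@@H]2C(=O)OCC(C(=O)OC(C)(C)C)=C[C@@H]12 | intermediate
35 | B-hand diol ester, tert-butyl (5aR,6S,9R,9aR)-9-hydroxy-9-(hydroxymethyl)-6-isopropyl-1-oxo-1,3,5a,6,7,8,9,9a-octahydro-2-benzoxepine-4-carboxylate | CC(C)[C@@H]1CC[C@](O)(CO)[C@@H]2C(=O)OCC(C(=O)OC(C)(C)C)=C[C@@H]12 | intermediate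
36 | coupled ester (half A: 9-methylidene lactone; half B: C9–OH, C9-CH2O-acyl, tert-butyl ester) | CC(C)[C@H]1CCC(=C)[C@H]2C(=O)OCC(C(=O)OC[C@@]3(O)CC[C@@H](C(C)C)[C@@H]4C=C(C(=O)OC(C)(C)C)COC(=O)[C@H]43)=C[C@H]12 | intermediate
37 | triol tert-butyl ester (tert-butyl ester of the target) | CC(C)[C@H]1CC[C@@](O)(CO)[C@H]2C(=O)OCC(C(=O)OC[C@@]3(O)CC[C@@H](C(C)C)[C@@H]4C=C(C(=O)OC(C)(C)C)COC(=O)[C@H]43)=C[C@H]12 | intermediate
38 | CNP0340505.1: half A (5aS,6R,9S,9aS) diol lactone, its C4 carboxyl esterified with the C9-CH2OH of half B (5aR,6S,9R,9aR), which carries the free C4 acid | CC(C)[C@H]1CC[C@@](O)(CO)[C@H]2C(=O)OCC(C(=O)OC[C@@]3(O)CC[C@@H](C(C)C)[C@@H]4C=C(C(=O)O)COC(=O)[C@H]43)=C[C@H]12 | target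

Total step count: 30 (steps 1–3 for the two cycloaddition partners, steps 4–15 for the half-A series, steps 16–27 for the half-B series, steps 28–30 from the union to the target).
Longest linear sequence: 17 steps (1, 2, 4–15, 28–30; the half-B branch 1, 2, 16–27, 28–30 is equally long).

Steps most likely to fail

1. Step 14 (ring-closing metathesis; step 26 is the same reaction on the mirror image and shares the risk and the answer). The ruthenium carbene may turn over poorly on the hindered C5a-vinyl group paired with an electron-poor 1,1-disubstituted alkene, or may couple two molecules through the vinyl groups instead of closing the seven-membered lactone. The fallback closes the ring by olefination instead and sets out from methylene lactone 14. The lactone is opened with MeNH(OMe)·HCl/AlMe3 to the hydroxy Weinreb amide F1, whose primary alcohol is oxidised (TEMPO, PhI(OAc)2, aqueous MeCN) to the amide acid F2. LiAlH4 at −78 °C, with the acid held as its lithium carboxylate, reduces the amide to the aldehyde acid F3. tert-Butyl 2-(diethoxyphosphoryl)acrylate and NaH then add the carboxylate in an oxa-Michael step and close C4=C5 by intramolecular Horner–Wadsworth–Emmons olefination, which comes back to the route at 20. For step 26 the same sequence sets out from 29 and passes through the mirror-image hydroxy Weinreb amide F4, amide acid F5 and aldehyde acid F6 to come back at 34.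

2. Step 28 (union of the halves). Acylation of the neopentyl-type primary alcohol may be slow enough that DMAP-promoted translactonisation of the diol (primary OH onto C1) or migration of the enoate double bond in the activated acid takes over. The fallback makes the same C–O bond by substitution and sets out from diol 35. Selective sulfonylation of the primary hydroxyl (TsCl, pyridine, DMAP) gives the primary tosylate F7, which DBU closes to the spiro-epoxide F8 with retention at C9. The caesium salt of acid 22 (Cs2CO3, DMF, 50 °C) then opens the epoxide at its CH2 terminus, which comes back to the route at 36.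

3. Step 29 (osmylation on the dimer). Turnover at the hindered alkene of the large substrate may be slow, so that attack on the two electron-poor ring alkenes or translactonisation of the newly formed diol during a long reaction in the amine-containing medium erodes the outcome. The fallback moves the osmylation ahead of the union and sets out from acid 22. OsO4/NMO gives the diol acid F9, and 2-methoxypropene/PPTS masks it as the acetonide acid F10. The mixed-anhydride esterification of step 28 with 35 gives the acetonide-protected dimer F11, and aqueous TFA removes the acetonide and the tert-butyl ester together, which comes back to the route at the target 38.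

Further compounds
F1 | step 14 | A-hand hydroxy Weinreb amide (C5 as N-methoxy-N-methylamide, C1 as CH2OH) | CC(C)[C@H]1CCC(=C)[C@@H](CO)[C@@H]1C(=O)N(C)OC
F2 | step 14 | A-hand amide acid (C5 Weinreb amide, C1 acid) | CC(C)[C@H]1CCC(=C)[C@@H](C(=O)O)[C@@H]1C(=O)N(C)OC
F3 | step 14 | A-hand aldehyde acid (C5 aldehyde, C1 acid) | CC(C)[C@H]1CCC(=C)[C@@H](C(=O)O)[C@@H]1C=O
F4 | step 26 | B-hand hydroxy Weinreb amide (enantiomer of F1) | CC(C)[C@@H]1CCC(=C)[C@H](CO)[C@H]1C(=O)N(C)OC
F5 | step 26 | B-hand amide acid (enantiomer of F2) | CC(C)[C@@H]1CCC(=C)[C@H](C(=O)O)[C@H]1C(=O)N(C)OC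
F6 | step 26 | B-hand aldehyde acid (enantiomer of F3) | CC(C)[C@@H]1CCC(=C)[C@H](C(=O)O)[C@H]1C=O
F7 | step 28 | B-hand primary tosylate of 35 | CC(C)[C@@H]1CC[C@](O)(COS(=O)(=O)c3ccc(C)cc3)[C@@H]2C(=O)OCC(C(=O)OC(C)(C)C)=C[C@@H]12
F8 | step 28 | B-hand spiro-epoxide tert-butyl ester (C9 spiro-oxirane, oxygen trans to C1) | CC(C)[C@@H]1CC[C@]3(CO3)[C@@H]2C(=O)OCC(C(=O)OC(C)(C)C)=C[C@@H]12
F9 | step 29 | A-hand diol acid, (5aS,6R,9S,9aS)-9-hydroxy-9-(hydroxymethyl)-6-isopropyl-1-oxo-1,3,5a,6,7,8,9,9a-octahydro-2-benzoxepine-4-carboxylic acid | CC(C)[C@H]1CC[C@@](O)(CO)[C@H]2C(=O)OCC(C(=O)O)=C[C@H]12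
F10 | step 29 | A-hand acetonide acid (C9 diol as isopropylidene acetal) | CC(C)[C@H]1CC[C@@]3(COC(C)(C)O3)[C@H]2C(=O)OCC(C(=O)O)=C[C@H]12
F11 | step 29 | acetonide-protected dimer tert-butyl ester | CC(C)[C@H]1CC[C@@]5(COC(C)(C)O5)[C@H]2C(=O)OCC(C(=O)OC[C@@]3(O)CC[C@@H](C(C)C)[C@@H]4C=C(C(=O)OC(C)(C)C)COC(=O)[C@H]43)=C[C@H]12
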